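Azulene numbering is used throughout: C1 ketone, C2 methylene, C3 carbinol bearing isopropyl, C3a/C8a ring fusion, C4 ester carbon, C6=C7 alkene.

Cuts, in retrosynthetic order: the C4–O acyl bond; C6=C7 (metathesis); C4–C5 (methallylation of a C3a aldehyde); C3–C3a together with C8–C8a (Prins–pinacol cascade); C1–C8 (ketone allylation); C2–C3 (aldol); C3a=C8a (Wittig).
Enabling feature: in the cyclopentanone, the C1 carbonyl sits next to quaternary C8a, which is a pinacol retron. C8a is bonded to C3a, and C3a to the tertiary carbinol C3 with its isopropyl group, which is a Prins retron. Ring atoms C1–C2–C3–C3a–C8a therefore unfold to an open-chain β-silyloxy isopropyl ketone whose carbinol carbon C1 carries an alkenyl and an allyl group.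
Forward order: the open chain is built first, the five-membered ring closes in step 10, and the seven-membered ring closes in step 14.
Stereochemistry: catalytic asymmetric allylboration sets C1 of the open chain. The cascade relays it to C8a, C3a and C3 and then erases it. C4 comes from a reagent-controlled Brown methallylation that is matched with the hydrogen-bonded aldehyde rotamer.

Key step: step 10

Assumption: the facial preference known for the CuF/iPr-DuPHOS allylcopper reagent with aryl and alkenyl methyl ketones is taken to hold here, with the α-branched alkenyl group as the large substituent. If the (5S) carbinol prevailed, the ligand antipode would be used.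

Step 1
Reactants: 1 (Z)-but-2-ene-1,4-diol
Product: 2 (Z)-1,4-bis(tert-butyldiphenylsilyloxy)but-2-ene
Conditions: TBDPSCl (2.2 equiv), imidazole, DMF, 0 °C → rt
Reagents that add atoms: tert-butyl(chloro)diphenylsilane, CC(C)(C)[Si](Cl)(c1ccccc1)c1ccccc1
Why: Imidazole-promoted silyl ether formation protects both primary alcohols of the symmetrical diol, so that one alkene cleavage later gives two molecules of the same aldehyde.

Step 2
Reactants: 2 (Z)-1,4-bis(tert-butyldiphenylsilyloxy)but-2-ene
Product: 4 2-(tert-butyldiphenylsilyloxy)acetaldehyde, via secondary ozonide 3 (not isolated)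
Conditions: O3, CH2Cl2, −78 °C; then PPh3, −78 °C → rt
Reagents that add atoms: ozone, [O-][O+]=O
Why: Ozonolysis with reductive work-up cleaves the only alkene into two equivalents of the α-silyloxy aldehyde, and silyl ethers are inert to ozone.

Step 3
Reactants: 4 2-(tert-butyldiphenylsilyloxy)acetaldehyde; 5 3-(triphenylphosphoranylidene)butan-2-one
Product: 6 (E)-5-(tert-butyldiphenylsilyloxy)-3-methylpent-3-en-2-one
Conditions: toluene, 90 °C
Reagents that add atoms: none
Why: Wittig olefination with a keto-stabilised, α-branched ylide reliably gives the (E)-trisubstituted enone, which fixes the C3a=C8a geometry that the cascade later reads out.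

Step 4
Reactants: 6 (E)-5-(tert-butyldiphenylsilyloxy)-3-methylpent-3-en-2-one; 7 isobutyraldehyde
Product: 9 (E)-1-(tert-butyldiphenylsilyloxy)-6-hydroxy-3,7-dimethyloct-2-en-4-one (racemic), via lithium dienolate 8 (not isolated)
Conditions: LDA, THF, −78 °C; then 7, −78 °C; AcOH quench
Reagents that add atoms: none
Why: Kinetic α′-deprotonation of the methyl ketone followed by a lithium aldol addition forms C2–C3, and the new carbinol centre is left racemic because step 8 oxidises it to the C3 ketone.

Step 5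
Reactants: 9 (E)-1-(tert-butyldiphenylsilyloxy)-6-hydroxy-3,7-dimethyloct-2-en-4-one (racemic)
Product: 10 (E)-1-(tert-butyldiphenylsilyloxy)-3,7-dimethyl-6-(triethylsilyloxy)oct-2-en-4-one (racemic)
Conditions: TESCl, imidazole, CH2Cl2, 0 °C → rt
Reagents that add atoms: chlorotriethylsilane, CC[Si](Cl)(CC)CC
Why: Silyl ether formation masks the free hydroxyl group, which would otherwise bind boron or copper and open a hydroxyl-directed, non-enantioselective allylation pathway in step 6.

Step 6
Reactants: 10 (E)-1-(tert-butyldiphenylsilyloxy)-3,7-dimethyl-6-(triethylsilyloxy)oct-2-en-4-one (racemic); 11 allylboronic acid pinacol ester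
Product: 12 (5R,6E)-8-(tert-butyldiphenylsilyloxy)-2,6-dimethyl-5-(prop-2-en-1-yl)-3-(triethylsilyloxy)oct-6-en-5-ol (both C3 epimers)
Conditions: 11 (1.5 equiv), CuF2·2H2O (3 mol %), (R,R)-iPr-DuPHOS (6 mol %), La(OiPr)3 (4.5 mol %), DMF, −40 °C; aq. NH4Cl
Reagents that add atoms: none
Why: This is a copper(I)-catalysed enantioselective allylboration of a ketone, in which the boronate transmetallates to a bisphosphine-bound allylcopper that adds 1,2 to the enone carbonyl, the ligand distinguishing the flat α-branched alkenyl group from the CH2 group and so setting the (5R) carbinol (future C1), while the remote racemic C3 centre only doubles the product into two epimers that share this configuration.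

Step 7
Reactants: 12 (5R,6E)-8-(tert-butyldiphenylsilyloxy)-2,6-dimethyl-5-(prop-2-en-1-yl)-3-(triethylsilyloxy)oct-6-en-5-ol (both C3 epimers)
Product: 13 (5R,6E)-8-(tert-butyldiphenylsilyloxy)-2,6-dimethyl-5-(prop-2-en-1-yl)oct-6-ene-3,5-diol (both C3 epimers)
Conditions: HF·pyridine, pyridine, THF, 0 °C
Reagents that add atoms: none
Why: In this buffered fluoride desilylation the triethylsilyl ether is cleaved far faster than the primary tert-butyldiphenylsilyl ether, and the medium is too mild to ionise the tertiary allylic alcohol.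

Step 8
Reactants: 13 (5R,6E)-8-(tert-butyldiphenylsilyloxy)-2,6-dimethyl-5-(prop-2-en-1-yl)oct-6-ene-3,5-diol (both C3 epimers)
Product: 14 (5R,6E)-8-(tert-butyldiphenylsilyloxy)-5-hydroxy-2,6-dimethyl-5-(prop-2-en-1-yl)oct-6-en-3-one
Conditions: Dess–Martin periodinane, CH2Cl2, 0 °C → rt
Reagents that add atoms: none
Why: Dess–Martin oxidation can act only on the secondary alcohol and merges the two C3 epimers into one β-hydroxy ketone with a single stereocentre, under conditions that are not basic enough for a retro-aldol reaction.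

Step 9
Reactants: 14 (5R,6E)-8-(tert-butyldiphenylsilyloxy)-5-hydroxy-2,6-dimethyl-5-(prop-2-en-1-yl)oct-6-en-3-one
Product: 15 (5R,6E)-8-(tert-butyldiphenylsilyloxy)-2,6-dimethyl-5-(prop-2-en-1-yl)-5-(trimethylsilyloxy)oct-6-en-3-one
Conditions: 1-(trimethylsilyl)imidazole, CH2Cl2, rt
Reagents that add atoms: 1-(trimethylsilyl)imidazole, C[Si](C)(C)n1ccnc1
Why: Silylation with an N-silylimidazole reaches hindered tertiary alcohols without a strong base or a silyl triflate, so neither retro-aldol cleavage nor silyl enol ether formation should compete.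

Step 10
Reactants: 15 (5R,6E)-8-(tert-butyldiphenylsilyloxy)-2,6-dimethyl-5-(prop-2-en-1-yl)-5-(trimethylsilyloxy)oct-6-en-3-one
Product: 18 (2R,3S,4R)-3-[(tert-butyldiphenylsilyloxy)methyl]-2-methyl-4-(propan-2-yl)-2-(prop-2-en-1-yl)-4-(trimethylsilyloxy)cyclopentan-1-one, via silyloxycarbenium ion 16 (not isolated), via cyclopentyl cation 17 (not isolated)
Conditions: Me3SiNTf2 (10 mol %), 2,6-di-tert-butyl-4-methylpyridine (15 mol %), CH2Cl2 (0.02 M), −78 → −40 °C
Reagents that add atoms: none
Why: Proposed new method: Me3SiNTf2 silylates the C3 ketone oxygen of 15 to give silyloxycarbenium ion 16, C3a of the trisubstituted alkene attacks C3 to give the tertiary C8a cation 17, and the allyl group then moves suprafacially from C1 to C8a while the C1 silyl ether collapses to the ketone and passes its Me3Si+ on to the next ketone, so that the step is a catalytic isomerisation. The closest known reaction types are the acetal-initiated Prins cyclisation terminated by a pinacol shift of alkenyl carbinol silyl ethers and the alkylaluminium halide-induced closure of γ,δ-unsaturated ketones to cyclopentyl cations that end in 1,2-alkyl shifts, and what is new is the silyl-activated ketone as initiator together with an exocyclic allyl group as the migrating group. The cyclopentane closes 5-endo-trig at the alkene and exo at the C=O+ unit, a mode that is open to cations of this kind although it is closed to anions and radicals. C8a is controlled by C1 because the allyl group can reach the cation only on the ring face that it already occupies, C3a by anti addition across the (E)-alkene from the C1–C8a rotamer in which the donor C1–allyl σ bond lies antiperiplanar to the incoming C3 and the acceptor C1–O bond lies near the alkene plane, and C3 by the isopropyl group turning away from the C4 side chain at the forming bond, which places C3–O cis to C4. The step needs the ketone to react before the tertiary allylic C1–O bond ionises or the C1–C2 bond breaks in a retro-aldol sense, and it needs the trisubstituted alkene to react in preference to the terminal one; the strongly Lewis acidic but non-nucleophilic silyl triflimide at low temperature, the hindered pyridine that removes traces of acid, the weakly basic OTBDPS oxygen and the much higher π-nucleophilicity of the trisubstituted alkene are there to secure this. Migration of the ring carbon C2 would give a strained cyclobutane, so allyl is the group that shifts.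

Step 11
Reactants: 18 (2R,3S,4R)-3-[(tert-butyldiphenylsilyloxy)methyl]-2-methyl-4-(propan-2-yl)-2-(prop-2-en-1-yl)-4-(trimethylsilyloxy)cyclopentan-1-one
Product: 19 (2R,3S,4R)-4-hydroxy-3-(hydroxymethyl)-2-methyl-4-(propan-2-yl)-2-(prop-2-en-1-yl)cyclopentan-1-one
Conditions: HF·pyridine, THF, 0 °C → rt
Reagents that add atoms: none
Why: Fluoride desilylation in a slightly acidic medium removes both silyl groups without the base that would trigger retro-aldol or E1cB loss at C3, and the unreactive tertiary C3–OH is kept free because it steers step 13.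

Step 12
Reactants: 19 (2R,3S,4R)-4-hydroxy-3-(hydroxymethyl)-2-methyl-4-(propan-2-yl)-2-(prop-2-en-1-yl)cyclopentan-1-one
Product: 20 (1R,2R,5R)-5-hydroxy-2-methyl-3-oxo-5-(propan-2-yl)-2-(prop-2-en-1-yl)cyclopentane-1-carbaldehyde
Conditions: Dess–Martin periodinane, CH2Cl2, 0 °C
Reagents that add atoms: none
Why: Dess–Martin oxidation converts the only oxidisable (primary) alcohol into the aldehyde under non-basic conditions, so C3a should not epimerise and the β-hydroxyl group should not be lost.

Step 13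
Reactants: 20 (1R,2R,5R)-5-hydroxy-2-methyl-3-oxo-5-(propan-2-yl)-2-(prop-2-en-1-yl)cyclopentane-1-carbaldehyde; 21 2-methylallylmagnesium chloride
Product: 23 (2R,3S,4R)-4-hydroxy-3-[(1S)-1-hydroxy-3-methylbut-3-en-1-yl]-2-methyl-4-(propan-2-yl)-2-(prop-2-en-1-yl)cyclopentan-1-one, via borinate ester 22 (not isolated)
Conditions: (−)-Ipc2BOMe, 21, Et2O, −78 → 0 °C; then 20, −78 °C; then HOCH2CH2NH2, rt
Reagents that add atoms: none
Why: In this Brown asymmetric methallylboration through a closed chair transition state the (+)-α-pinene-derived borane adds to the Si face of the aldehyde and sets (4S), this face is also the exposed one in the rotamer held by the C3–OH···O=C4 hydrogen bond, and the hindered C1 ketone does not react at −78 °C.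

Step 14
Reactants: 23 (2R,3S,4R)-4-hydroxy-3-[(1S)-1-hydroxy-3-methylbut-3-en-1-yl]-2-methyl-4-(propan-2-yl)-2-(prop-2-en-1-yl)cyclopentan-1-one
Product: 24 (3R,3aS,4S,8aR)-3,4-dihydroxy-6,8a-dimethyl-3-(propan-2-yl)-3,3a,4,5,8,8a-hexahydroazulen-1(2H)-one
Conditions: Grubbs second-generation catalyst (5 mol %), CH2Cl2 (2 mM), 40 °C
Reagents that add atoms: none
Why: Ring-closing metathesis of the monosubstituted with the 1,1-disubstituted alkene forms the trisubstituted C6=C7 bond and the seven-membered ring, the trans-disposed chains on C8a and C3a giving the little-strained trans-fused hydroazulene while loss of ethene drives the reaction.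

Step 15
Reactants: 24 (3R,3aS,4S,8aR)-3,4-dihydroxy-6,8a-dimethyl-3-(propan-2-yl)-3,3a,4,5,8,8a-hexahydroazulen-1(2H)-one; 25 4-(tert-butyldimethylsilyloxy)benzoic acid
Product: 26 (3R,3aS,4S,8aR)-3-hydroxy-6,8a-dimethyl-1-oxo-3-(propan-2-yl)-1,2,3,3a,4,5,8,8a-octahydroazulen-4-yl 4-(tert-butyldimethylsilyloxy)benzoate
Conditions: DCC, DMAP (cat.), CH2Cl2, rt
Reagents that add atoms: none
Why: Steglich esterification acylates only the secondary C4–OH with retention, because the tertiary C3–OH flanked by isopropyl is too hindered to compete.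

Step 16
Reactants: 26 (3R,3aS,4S,8aR)-3-hydroxy-6,8a-dimethyl-1-oxo-3-(propan-2-yl)-1,2,3,3a,4,5,8,8a-octahydroazulen-4-yl 4-(tert-butyldimethylsilyloxy)benzoate
Product: 27 (3R,3aS,4S,8aR)-3-hydroxy-6,8a-dimethyl-1-oxo-3-(propan-2-yl)-1,2,3,3a,4,5,8,8a-octahydroazulen-4-yl 4-hydroxybenzoate (CNP0238517.1)
Conditions: TBAF, AcOH (1:1), THF, 0 °C
Reagents that add atoms: none
Why: Fluoride cleavage of the aryl silyl ether is fast, and the acetic acid buffer keeps the ester and the β-hydroxy ketone away from basic fluoride or phenoxide.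

Compound list
1 | (Z)-but-2-ene-1,4-diol | OC/C=C\CO | starting material
2 | (Z)-1,4-bis(tert-butyldiphenylsilyloxy)but-2-ene | CC(C)(C)[Si](c1ccccc1)(c1ccccc1)OC/C=C\CO[Si](c1ccccc1)(c1ccccc1)C(C)(C)C | intermediate
3 | 3,5-bis[(tert-butyldiphenylsilyloxy)methyl]-1,2,4-trioxolane (secondary ozonide) | CC(C)(C)[Si](c1ccccc1)(c1ccccc1)OCC1OOC(CO[Si](c2ccccc2)(c2ccccc2)C(C)(C)C)O1 | intermediate
4 | 2-(tert-butyldiphenylsilyloxy)acetaldehyde | O=CCO[Si](c1ccccc1)(c1ccccc1)C(C)(C)C | intermediate
5 | 3-(triphenylphosphoranylidene)butan-2-one | CC(=O)C(C)=P(c1ccccc1)(c1ccccc1)c1ccccc1 | starting material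
6 | (E)-5-(tert-butyldiphenylsilyloxy)-3-methylpent-3-en-2-one | CC(=O)/C(C)=C/CO[Si](c1ccccc1)(c1ccccc1)C(C)(C)C | intermediate
7 | isobutyraldehyde | CC(C)C=O | starting material
8 | lithium (E)-5-(tert-butyldiphenylsilyloxy)-3-methylpenta-1,3-dien-2-olate | [Li]OC(=C)/C(C)=C/CO[Si](c1ccccc1)(c1ccccc1)C(C)(C)C | intermediate
9 | (E)-1-(tert-butyldiphenylsilyloxy)-6-hydroxy-3,7-dimethyloct-2-en-4-one (racemic) | CC(C)C(O)CC(=O)/C(C)=C/CO[Si](c1ccccc1)(c1ccccc1)C(C)(C)C | intermediate
10 | (E)-1-(tert-butyldiphenylsilyloxy)-3,7-dimethyl-6-(triethylsilyloxy)oct-2-en-4-one (racemic) | CC[Si](CC)(CC)OC(CC(=O)/C(C)=C/CO[Si](c1ccccc1)(c1ccccc1)C(C)(C)C)C(C)C | intermediate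
11 | allylboronic acid pinacol ester | C=CCB1OC(C)(C)C(C)(C)O1 | starting material
12 | (5R,6E)-8-(tert-butyldiphenylsilyloxy)-2,6-dimethyl-5-(prop-2-en-1-yl)-3-(triethylsilyloxy)oct-6-en-5-ol (both C3 epimers) | C=CC[C@@](O)(CC(O[Si](CC)(CC)CC)C(C)C)/C(C)=C/CO[Si](c1ccccc1)(c1ccccc1)C(C)(C)C | intermediate
13 | (5R,6E)-8-(tert-butyldiphenylsilyloxy)-2,6-dimethyl-5-(prop-2-en-1-yl)oct-6-ene-3,5-diol (both C3 epimers) | C=CC[C@@](O)(CC(O)C(C)C)/C(C)=C/CO[Si](c1ccccc1)(c1ccccc1)C(C)(C)C | intermediate
14 | (5R,6E)-8-(tert-butyldiphenylsilyloxy)-5-hydroxy-2,6-dimethyl-5-(prop-2-en-1-yl)oct-6-en-3-one | C=CC[C@@](O)(CC(=O)C(C)C)/C(C)=C/CO[Si](c1ccccc1)(c1ccccc1)C(C)(C)C | intermediate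
15 | (5R,6E)-8-(tert-butyldiphenylsilyloxy)-2,6-dimethyl-5-(prop-2-en-1-yl)-5-(trimethylsilyloxy)oct-6-en-3-one | C=CC[C@@](O[Si](C)(C)C)(CC(=O)C(C)C)/C(C)=C/CO[Si](c1ccccc1)(c1ccccc1)C(C)(C)C | intermediate
16 | O-trimethylsilylated ketone of 15 (silyloxycarbenium ion) | C=CC[C@@](O[Si](C)(C)C)(CC(=[O+][Si](C)(C)C)C(C)C)/C(C)=C/CO[Si](c1ccccc1)(c1ccccc1)C(C)(C)C | intermediate
17 | tertiary cyclopentyl cation at C8a, with allyl and OSiMe3 on C1, OSiMe3 and isopropyl on C3, and CH2OTBDPS on C3a | C=CC[C@@]1(O[Si](C)(C)C)C[C@@](O[Si](C)(C)C)(C(C)C)[C@H](CO[Si](c2ccccc2)(c2ccccc2)C(C)(C)C)[C+]1C | intermediate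
18 | (2R,3S,4R)-3-[(tert-butyldiphenylsilyloxy)methyl]-2-methyl-4-(propan-2-yl)-2-(prop-2-en-1-yl)-4-(trimethylsilyloxy)cyclopentan-1-one | C=CC[C@@]1(C)C(=O)C[C@@](O[Si](C)(C)C)(C(C)C)[C@@H]1CO[Si](c2ccccc2)(c2ccccc2)C(C)(C)C | intermediate
19 | (2R,3S,4R)-4-hydroxy-3-(hydroxymethyl)-2-methyl-4-(propan-2-yl)-2-(prop-2-en-1-yl)cyclopentan-1-one | C=CC[C@@]1(C)C(=O)C[C@@](O)(C(C)C)[C@@H]1CO | intermediate
20 | (1R,2R,5R)-5-hydroxy-2-methyl-3-oxo-5-(propan-2-yl)-2-(prop-2-en-1-yl)cyclopentane-1-carbaldehyde | C=CC[C@@]1(C)C(=O)C[C@@](O)(C(C)C)[C@@H]1C=O | intermediate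
21 | 2-methylallylmagnesium chloride | CC(=C)C[Mg]Cl | starting material
22 | diisopinocampheylborinate of 23 at the C4 oxygen | C=CC[C@@]1(C)C(=O)C[C@@](O)(C(C)C)[C@@H]1[C@H](CC(C)=C)OB([C@@H]2C[C@@H]3C[C@H]([C@H]2C)C3(C)C)[C@@H]2C[C@@H]3C[C@H]([C@H]2C)C3(C)C | intermediate
23 | (2R,3S,4R)-4-hydroxy-3-[(1S)-1-hydroxy-3-methylbut-3-en-1-yl]-2-methyl-4-(propan-2-yl)-2-(prop-2-en-1-yl)cyclopentan-1-one | C=CC[C@@]1(C)C(=O)C[C@@](O)(C(C)C)[C@@H]1[C@@H](O)CC(C)=C | intermediate
24 | (3R,3aS,4S,8aR)-3,4-dihydroxy-6,8a-dimethyl-3-(propan-2-yl)-3,3a,4,5,8,8a-hexahydroazulen-1(2H)-one | CC1=CC[C@@]2(C)C(=O)C[C@@](O)(C(C)C)[C@@H]2[C@@H](O)C1 | intermediate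
25 | 4-(tert-butyldimethylsilyloxy)benzoic acid | CC(C)(C)[Si](C)(C)Oc1ccc(cc1)C(=O)O | starting material
26 | (3R,3aS,4S,8aR)-3-hydroxy-6,8a-dimethyl-1-oxo-3-(propan-2-yl)-1,2,3,3a,4,5,8,8a-octahydroazulen-4-yl 4-(tert-butyldimethylsilyloxy)benzoate | CC1=CC[C@@]2(C)C(=O)C[C@@](O)(C(C)C)[C@@H]2[C@@H](OC(=O)c3ccc(O[Si](C)(C)C(C)(C)C)cc3)C1 | intermediate
27 | (3R,3aS,4S,8aR)-3-hydroxy-6,8a-dimethyl-1-oxo-3-(propan-2-yl)-1,2,3,3a,4,5,8,8a-octahydroazulen-4-yl 4-hydroxybenzoate | CC1=CC[C@@]2(C)C(=O)C[C@@](O)(C(C)C)[C@@H]2[C@@H](OC(=O)c2ccc(O)cc2)C1 | target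

Total step count: 16. Longest linear sequence: 16 steps (1 → 27); all coupling partners are purchased.

Steps most likely to fail

1. Step 10 (key step).
- What may go wrong: silylation of the hindered ketone may be outrun by ionisation of the tertiary allylic C1–O bond. It may also be outrun by retro-aldol-type cleavage of C1–C2 in the activated β-silyloxy ketone, which on recombination would also erode the C1 configuration. The C8a cation may lose a proton from its methyl group instead of accepting the allyl group, and facial selectivity at C3 or C3a may be poor.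
- Fallback, known reactions only, leaving the route at 14 and returning at 19: the alkene is turned into an allylmetal, so that the ring closes by a polar addition and the cation is generated afterwards in the closed ring.
- Allylic oxidation of the only allylic methyl group of 14 (cat. SeO2, t-BuOOH, CH2Cl2) gives (5R,6E)-8-(tert-butyldiphenylsilyloxy)-5-hydroxy-6-(hydroxymethyl)-2-methyl-5-(prop-2-en-1-yl)oct-6-en-3-one F1.
- Appel bromination (CBr4, PPh3, CH2Cl2) gives (5R,6Z)-6-(bromomethyl)-8-(tert-butyldiphenylsilyloxy)-5-hydroxy-2-methyl-5-(prop-2-en-1-yl)oct-6-en-3-one F2.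
- An intramolecular indium Barbier allylation (In, THF–H2O) joins C3a, the γ-carbon of the allylindium, to the ketone carbon C3. It gives (1R,3R,4S)-4-[(tert-butyldiphenylsilyloxy)methyl]-5-methylidene-3-(propan-2-yl)-1-(prop-2-en-1-yl)cyclopentane-1,3-diol F3. A metal bridging the two oxygens is expected to favour the cis-1,3-diol.
- An acid-induced semipinacol rearrangement of this allylic alcohol (cat. camphorsulfonic acid, CH2Cl2) protonates the exocyclic methylene and shifts the allyl group from C1 to C8a. It gives (2R,3S,4R)-3-[(tert-butyldiphenylsilyloxy)methyl]-4-hydroxy-2-methyl-4-(propan-2-yl)-2-(prop-2-en-1-yl)cyclopentan-1-one F4. HF·pyridine then gives 19.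

2. Step 6.
- What may go wrong: the ligand may distinguish poorly between the alkenyl and the CH2 substituent, the two enantiomers of racemic 10 may respond unequally to the catalyst, and addition to the hindered ketone may be slow.
- Fallback, leaving the route at 6 and returning at 14: the enantiomer problem is turned into a separation of diastereomers by making the temporary C3 carbinol enantioenriched.
- A direct zinc-catalysed asymmetric aldol addition of 6 to 7 (Et2Zn, (S,S)-ProPhenol, 4 Å molecular sieves, THF) gives (2E,6R)-1-(tert-butyldiphenylsilyloxy)-6-hydroxy-3,7-dimethyloct-2-en-4-one F5. It is drawn as the (R) carbinol, but either antipode serves because the centre is erased later.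
- TESCl/imidazole gives (2E,6R)-1-(tert-butyldiphenylsilyloxy)-3,7-dimethyl-6-(triethylsilyloxy)oct-2-en-4-one F6.
- Allylation with 11 under the conditions of step 6, or simply with allylmagnesium bromide, now gives C5 epimers that are diastereomers. Chromatography delivers (3R,5R,6E)-8-(tert-butyldiphenylsilyloxy)-2,6-dimethyl-5-(prop-2-en-1-yl)-3-(triethylsilyloxy)oct-6-en-5-ol F7.
- Buffered HF·pyridine gives (3R,5R,6E)-8-(tert-butyldiphenylsilyloxy)-2,6-dimethyl-5-(prop-2-en-1-yl)oct-6-ene-3,5-diol F8. Its relative configuration can be checked on the derived acetonide, and Dess–Martin oxidation gives 14.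

3. Step 13.
- What may go wrong: facial selectivity at the neopentyl-type aldehyde may be poor if the substrate bias opposes the reagent, the free C3–OH may protonolyse the borane, and the addition may be sluggish.
- Fallback, leaving the route at 20 and returning at 26: the opposite epimer is made on purpose and C4 is inverted during esterification.
- Methallylboration with the (−)-α-pinene-derived borane gives (2R,3S,4R)-4-hydroxy-3-[(1R)-1-hydroxy-3-methylbut-3-en-1-yl]-2-methyl-4-(propan-2-yl)-2-(prop-2-en-1-yl)cyclopentan-1-one F9.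
- Ring-closing metathesis as in step 14 gives (3R,3aS,4R,8aR)-3,4-dihydroxy-6,8a-dimethyl-3-(propan-2-yl)-3,3a,4,5,8,8a-hexahydroazulen-1(2H)-one F10.
- Mitsunobu esterification with 25 (PPh3, DIAD, toluene) gives 26 with inversion at C4.

Further compounds
F1 | step 10 | (5R,6E)-8-(tert-butyldiphenylsilyloxy)-5-hydroxy-6-(hydroxymethyl)-2-methyl-5-(prop-2-en-1-yl)oct-6-en-3-one | C=CC[C@@](O)(CC(=O)C(C)C)/C(CO)=C/CO[Si](c1ccccc1)(c1ccccc1)C(C)(C)C
F2 | step 10 | (5R,6Z)-6-(bromomethyl)-8-(tert-butyldiphenylsilyloxy)-5-hydroxy-2-methyl-5-(prop-2-en-1-yl)oct-6-en-3-one | C=CC[C@@](O)(CC(=O)C(C)C)/C(CBr)=C/CO[Si](c1ccccc1)(c1ccccc1)C(C)(C)C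
F3 | step 10 | (1R,3R,4S)-4-[(tert-butyldiphenylsilyloxy)methyl]-5-methylidene-3-(propan-2-yl)-1-(prop-2-en-1-yl)cyclopentane-1,3-diol | C=CC[C@@]1(O)C[C@@](O)(C(C)C)[C@H](CO[Si](c2ccccc2)(c2ccccc2)C(C)(C)C)C1=C
F4 | step 10 | (2R,3S,4R)-3-[(tert-butyldiphenylsilyloxy)methyl]-4-hydroxy-2-methyl-4-(propan-2-yl)-2-(prop-2-en-1-yl)cyclopentan-1-one | C=CC[C@@]1(C)C(=O)C[C@@](O)(C(C)C)[C@@H]1CO[Si](c2ccccc2)(c2ccccc2)C(C)(C)C
F5 | step 6 | (2E,6R)-1-(tert-butyldiphenylsilyloxy)-6-hydroxy-3,7-dimethyloct-2-en-4-one | CC(C)[C@H](O)CC(=O)/C(C)=C/CO[Si](c1ccccc1)(c1ccccc1)C(C)(C)C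
F6 | step 6 | (2E,6R)-1-(tert-butyldiphenylsilyloxy)-3,7-dimethyl-6-(triethylsilyloxy)oct-2-en-4-one | CC(C)[C@H](O[Si](CC)(CC)CC)CC(=O)/C(C)=C/CO[Si](c1ccccc1)(c1ccccc1)C(C)(C)C
F7 | step 6 | (3R,5R,6E)-8-(tert-butyldiphenylsilyloxy)-2,6-dimethyl-5-(prop-2-en-1-yl)-3-(triethylsilyloxy)oct-6-en-5-ol | C=CC[C@@](O)(C[C@@H](O[Si](CC)(CC)CC)C(C)C)/C(C)=C/CO[Si](c1ccccc1)(c1ccccc1)C(C)(C)C
F8 | step 6 | (3R,5R,6E)-8-(tert-butyldiphenylsilyloxy)-2,6-dimethyl-5-(prop-2-en-1-yl)oct-6-ene-3,5-diol | C=CC[C@@](O)(C[C@@H](O)C(C)C)/C(C)=C/CO[Si](c1ccccc1)(c1ccccc1)C(C)(C)C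
F9 | step 13 | (2R,3S,4R)-4-hydroxy-3-[(1R)-1-hydroxy-3-methylbut-3-en-1-yl]-2-methyl-4-(propan-2-yl)-2-(prop-2-en-1-yl)cyclopentan-1-one | C=CC[C@@]1(C)C(=O)C[C@@](O)(C(C)C)[C@@H]1[C@H](O)CC(C)=C
F10 | step 13 | (3R,3aS,4R,8aR)-3,4-dihydroxy-6,8a-dimethyl-3-(propan-2-yl)-3,3a,4,5,8,8a-hexahydroazulen-1(2H)-one | CC1=CC[C@@]2(C)C(=O)C[C@@](O)(C(C)C)[C@@H]2[C@H](O)C1
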